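**Retrosynthetic overview**
1. C2–C3 is cut last: a Nozaki–Hiyama–Kishi closure of the ten-membered carbocycle from the seco-lactone 31 (E-alkenyl iodide plus Z-enal).
2. The γ-lactone (O6–C12) comes from desilylation and lactonisation of ester 28; the C8 angelate is put on the free C8–OH just before.
3. C7–C8 is cut by a late indium Barbier-type allylation joining fragment A (allylic bromide 14: C3–C7, C11–C13, C15) and fragment B (aldehyde 23: C1, C2, C8–C10, C14); it sets C7 and C8.
4. Fragment A comes from propargyl alcohol and methyl propiolate (C6 by asymmetric alkynylation); fragment B from methallyl alcohol (C10 by Sharpless epoxidation).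
5. Ring order: lactone first (step 18), then the cyclodecadiene (step 20).

Assumption 1: locants C1–C15 are the germacranolide locants of the target (C1=C2, C3–OH, C4(C15)=C5, C6–O lactone, C7, C8–O angelate, C9, C10(C14)–OH, C11(=C13), C12=O).
Assumption 2: (S,S)-ProPhenol is taken as the ligand enantiomer that gives the 4R carbinol 9; if it gives 4S, the mirror-image ligand is used.

**Fragment A**

Step 1
Reactants: 1 prop-2-yn-1-ol
Product: 3 (Z)-3-iodo-2-methylprop-2-en-1-ol, via alkenylmagnesium alkoxide 2 (not isolated)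
Conditions: MeMgBr (2.5 equiv), CuI (10 mol%), THF, −10 °C to rt; then I2, −10 °C
Reagents that add atoms: methylmagnesium bromide, C[Mg]Br; iodine, [I][I]
Why: Copper-catalysed anti-carbomagnesiation of the magnesium propargyl alkoxide puts the methyl on C4 and magnesium on C5 cis to the chelating CH2O group, and iodinolysis with retention gives the Z-alkene that becomes the 4,5-cis olefin.

Step 2
Reactants: 3 (Z)-3-iodo-2-methylprop-2-en-1-ol
Product: 4 (Z)-tert-butyl[(3-iodo-2-methylprop-2-en-1-yl)oxy]dimethylsilane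
Conditions: TBSCl, imidazole, DMF, rt
Reagents that add atoms: tert-butyldimethylsilyl chloride, CC(C)(C)[Si](C)(C)Cl
Why: Standard silylation of the primary alcohol; the silyl ether survives the organolithium, zinc and aluminium steps that follow.

Step 3
Reactants: 4 (Z)-tert-butyl[(3-iodo-2-methylprop-2-en-1-yl)oxy]dimethylsilane
Product: 6 (Z)-4-(tert-butyldimethylsilyloxy)-3-methylbut-2-enal, via alkenyllithium 5 (not isolated)
Conditions: t-BuLi (2.1 equiv), Et2O, −78 °C; then DMF, −78 to 0 °C; aq. NH4Cl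
Reagents that add atoms: N,N-dimethylformamide, CN(C)C=O
Why: Iodine–lithium exchange goes with retention of alkene geometry and formylation of the alkenyllithium with DMF gives the Z-enal (C6).

Step 4
Reactants: 6 (Z)-4-(tert-butyldimethylsilyloxy)-3-methylbut-2-enal; 7 methyl prop-2-ynoate
Product: 9 methyl (4R,5Z)-7-(tert-butyldimethylsilyloxy)-4-hydroxy-6-methylhept-5-en-2-ynoate, via methylzinc alkynylide 8 (not isolated)
Conditions: Me2Zn (3 equiv), (S,S)-ProPhenol (10 mol%), Ph3P=O (20 mol%), toluene, 4 °C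
Reagents that add atoms: none
Why: Zinc–ProPhenol catalysed enantioselective alkynylation of an enal, in which the chiral dinuclear zinc catalyst delivers the alkynyl group to one aldehyde face and sets C6 (4R here) by reagent control.

Step 5
Reactants: 9 methyl (4R,5Z)-7-(tert-butyldimethylsilyloxy)-4-hydroxy-6-methylhept-5-en-2-ynoate
Product: 11 methyl (2Z,4R,5Z)-7-(tert-butyldimethylsilyloxy)-4-hydroxy-2-iodo-6-methylhepta-2,5-dienoate, via cyclic alkenylaluminate 10 (not isolated)
Conditions: NaAlH2(OCH2CH2OMe)2 (1.5 equiv), THF, −72 °C; then I2, −72 to −20 °C; aq. KNaC4H4O6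
Reagents that add atoms: iodine, [I][I]
Why: Hydroxyl-directed trans-hydroalumination delivers hydride to C7 and aluminium to C11 inside a five-membered alkoxyaluminate, and iodinolysis with retention gives the α-iodo enoate with iodine cis to C6.

Step 6
Reactants: 11 methyl (2Z,4R,5Z)-7-(tert-butyldimethylsilyloxy)-4-hydroxy-2-iodo-6-methylhepta-2,5-dienoate
Product: 12 methyl (2Z,4R,5Z)-4,7-bis(tert-butyldimethylsilyloxy)-2-iodo-6-methylhepta-2,5-dienoate
Conditions: TBSOTf, 2,6-lutidine, CH2Cl2, −78 to 0 °C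
Reagents that add atoms: tert-butyldimethylsilyl triflate, CC(C)(C)[Si](C)(C)OS(=O)(=O)C(F)(F)F
Why: Silylation of the secondary allylic alcohol gives a bulky, non-chelating C6 substituent needed for facial control in the fragment coupling.

Step 7
Reactants: 12 methyl (2Z,4R,5Z)-4,7-bis(tert-butyldimethylsilyloxy)-2-iodo-6-methylhepta-2,5-dienoate
Product: 13 methyl (2E,4R,5Z)-4,7-bis(tert-butyldimethylsilyloxy)-2-(hydroxymethyl)-6-methylhepta-2,5-dienoate
Conditions: Bu3SnCH2OH (1.5 equiv), Pd(PPh3)4 (5 mol%), 1,4-dioxane, 90 °C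
Reagents that add atoms: (tributylstannyl)methanol, CCCC[Sn](CCCC)(CCCC)CO
Why: Stille cross-coupling (hydroxymethyl transfer) at the activated α-iodo enoate goes with retention of alkene geometry and installs C13 cis to C6.

Step 8
Reactants: 13 methyl (2E,4R,5Z)-4,7-bis(tert-butyldimethylsilyloxy)-2-(hydroxymethyl)-6-methylhepta-2,5-dienoate
Product: 14 methyl (2Z,4R,5Z)-2-(bromomethyl)-4,7-bis(tert-butyldimethylsilyloxy)-6-methylhepta-2,5-dienoate (fragment A)
Conditions: CBr4, PPh3, 2,6-lutidine, CH2Cl2, 0 °C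
Reagents that add atoms: tetrabromomethane, BrC(Br)(Br)Br
Why: Appel bromination substitutes the primary allylic alcohol directly (SN2), without allylic transposition or loss of alkene geometry.

**Fragment B**

Step 9
Reactants: 15 2-methylprop-2-en-1-ol
Product: 16 (S)-(2-methyloxiran-2-yl)methanol
Conditions: Ti(OiPr)4 (5 mol%), L-(+)-diisopropyl tartrate (6 mol%), t-BuOOH, 4 Å MS, CH2Cl2, −20 °C
Reagents that add atoms: tert-butyl hydroperoxide, CC(C)(C)OO
Why: Sharpless asymmetric epoxidation; the L-(+)-tartrate complex delivers oxygen to the alkene face that gives the (S)-epoxide, which fixes C10.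

Step 10
Reactants: 16 (S)-(2-methyloxiran-2-yl)methanol
Product: 17 (R)-2-methylpent-4-ene-1,2-diol
Conditions: CH2=CHMgBr (3 equiv), CuI (15 mol%), THF, −40 to 0 °C
Reagents that add atoms: vinylmagnesium bromide, C=C[Mg]Br
Why: Copper-catalysed Grignard opening of the 2,2-disubstituted epoxide occurs by SN2 attack at the unsubstituted CH2 (C9), so the quaternary stereocentre is untouched.

Step 11
Reactants: 17 (R)-2-methylpent-4-ene-1,2-diol
Product: 18 (R)-2-methyl-1,2-bis(triethylsilyloxy)pent-4-ene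
Conditions: Et3SiOTf (2.4 equiv), 2,6-lutidine, CH2Cl2, −78 to 0 °C
Reagents that add atoms: triethylsilyl triflate, CC[Si](CC)(CC)OS(=O)(=O)C(F)(F)F
Why: The silyl triflate is reactive enough to silylate the tertiary as well as the primary hydroxyl.

Step 12
Reactants: 18 (R)-2-methyl-1,2-bis(triethylsilyloxy)pent-4-ene
Product: 19 (R)-2-methyl-2-(triethylsilyloxy)pent-4-en-1-ol
Conditions: PPTS (10 mol%), MeOH/CH2Cl2 (1:4), −10 °C
Reagents that add atoms: none
Why: Acid-catalysed methanolysis cleaves the unhindered primary triethylsilyl ether much faster than the tertiary one.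

Step 13
Reactants: 19 (R)-2-methyl-2-(triethylsilyloxy)pent-4-en-1-ol
Product: 20 (R)-2-methyl-2-(triethylsilyloxy)pent-4-enal
Conditions: Dess–Martin periodinane, NaHCO3, CH2Cl2, 0 °C to rt
Reagents that add atoms: none
Why: Dess–Martin oxidation gives the aldehyde, which has no α-hydrogen and so cannot epimerise.

Step 14
Reactants: 20 (R)-2-methyl-2-(triethylsilyloxy)pent-4-enal
Product: 21 triethyl{[(3R,1E)-1-iodo-3-methylhexa-1,5-dien-3-yl]oxy}silane
Conditions: CrCl2 (6 equiv), CHI3 (2 equiv), THF/1,4-dioxane (1:6), 0 °C to rt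
Reagents that add atoms: iodoform, IC(I)I
Why: Takai olefination with the geminal dichromium reagent converts the hindered aldehyde into the E-alkenyl iodide (C1=C2).

Step 15
Reactants: 21 triethyl{[(3R,1E)-1-iodo-3-methylhexa-1,5-dien-3-yl]oxy}silane
Product: 23 (3R,4E)-5-iodo-3-methyl-3-(triethylsilyloxy)pent-4-enal (fragment B), via diol 22 (not isolated)
Conditions: OsO4 (2 mol%), NaIO4 (4 equiv), 2,6-lutidine, 1,4-dioxane/H2O (3:1), rt
Reagents that add atoms: osmium tetroxide, O=[Os](=O)(=O)=O; sodium periodate, [Na+].[O-]I(=O)(=O)=O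
Why: Lemieux–Johnson cleavage, in which OsO4 dihydroxylates the monosubstituted alkene in preference to the hindered, electron-poor iodoalkene and periodate cleaves the diol to the C8 aldehyde.

**Coupling and endgame**

Step 16
Reactants: 14 methyl (2Z,4R,5Z)-2-(bromomethyl)-4,7-bis(tert-butyldimethylsilyloxy)-6-methylhepta-2,5-dienoate; 23 (3R,4E)-5-iodo-3-methyl-3-(triethylsilyloxy)pent-4-enal
Product: 25 methyl (3R,4R,6R,7E)-3-[(1R,2Z)-1,4-bis(tert-butyldimethylsilyloxy)-3-methylbut-2-en-1-yl]-4-hydroxy-8-iodo-6-methyl-2-methylidene-6-(triethylsilyloxy)oct-7-enoate, via allylindium bromide 24 (not isolated)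
Conditions: In powder (2 equiv), THF/H2O (3:1), rt
Reagents that add atoms: none
Why: Indium Barbier-type allylation through a closed six-membered transition state: the (Z)-allylindium keeps its geometry and gives the 7,8-syn adduct, while allylic 1,3-strain holds H-6 in the alkene plane so the aldehyde bonds to C7 anti to the bulky silyloxy group, giving 6R,7R,8R.

Step 17
Reactants: 25 (the C8 alcohol from step 16); 26 (Z)-2-methylbut-2-enoic acid (angelic acid)
Product: 28 methyl (3R,4R,6R,7E)-3-[(1R,2Z)-1,4-bis(tert-butyldimethylsilyloxy)-3-methylbut-2-en-1-yl]-8-iodo-6-methyl-4-{[(2Z)-2-methylbut-2-enoyl]oxy}-2-methylidene-6-(triethylsilyloxy)oct-7-enoate, via mixed anhydride 27 (not isolated)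
Conditions: 26, 2,4,6-trichlorobenzoyl chloride, Et3N, toluene, rt, 2 h; then 25, 75 °C
Reagents that add atoms: none
Why: Yamaguchi-type mixed-anhydride esterification run without a nucleophilic catalyst acylates the secondary alcohol while keeping the Z geometry of the angelate.

Step 18
Reactants: 28 (the angelate from step 17)
Product: 30 (1R,3R,4E)-3-hydroxy-1-{(2R,3R)-2-[(1Z)-3-hydroxy-2-methylprop-1-en-1-yl]-4-methylidene-5-oxooxolan-3-yl}-5-iodo-3-methylpent-4-en-1-yl (2Z)-2-methylbut-2-enoate, via triol ester 29 (not isolated)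
Conditions: HF·pyridine, pyridine, THF, 0 °C to rt; then PPTS (cat.), CH2Cl2, rt
Reagents that add atoms: none
Why: Fluoride-mediated cleavage of all three silyl ethers frees the C6 hydroxyl, which lactonises onto the methyl ester (five-membered ring, C8 already acylated) to give the 6,7-trans α-methylene lactone without touching a stereocentre.

Step 19
Reactants: 30 (the lactone diol from step 18)
Product: 31 (1R,3R,4E)-3-hydroxy-5-iodo-3-methyl-1-{(2R,3R)-2-[(1Z)-2-methyl-3-oxoprop-1-en-1-yl]-4-methylidene-5-oxooxolan-3-yl}pent-4-en-1-yl (2Z)-2-methylbut-2-enoate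
Conditions: Dess–Martin periodinane, NaHCO3, CH2Cl2, 0 °C
Reagents that add atoms: none
Why: Buffered Dess–Martin oxidation converts the primary allylic alcohol into the Z-enal (C3) while the tertiary C10 alcohol cannot be oxidised.

Step 20
Reactants: 31 (the iodo enal from step 19)
Product: 33 (3aR,4R,6R,7E,9R,10Z,11aR)-6,9-dihydroxy-6,10-dimethyl-3-methylidene-2-oxo-2,3,3a,4,5,6,9,11a-octahydrocyclodeca[b]furan-4-yl (2Z)-2-methylbut-2-enoate (target), via alkenylchromium dichloride 32 (not isolated)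
Conditions: CrCl2 (15 equiv), NiCl2 (0.2 equiv), DMSO/THF (3:1), 2 mM, rt, slow addition
Reagents that add atoms: none
Why: Nozaki–Hiyama–Kishi macrocyclisation: zerovalent nickel inserts into the C–I bond, transmetalation gives the E-alkenylchromium species (trivalent chromium) that adds only to the aldehyde, and the C3 carbinol is set by macrocyclic substrate control (attack on the exposed face of the Z-enal, expected 3R).

**Compound list**
1 | prop-2-yn-1-ol | C#CCO | starting material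
2 | (Z)-bromomagnesium 3-(bromomagnesio)-2-methylprop-2-en-1-olate (not isolated) | Br[Mg]/C=C(/C)CO[Mg]Br | intermediate
3 | (Z)-3-iodo-2-methylprop-2-en-1-ol | I/C=C(/C)CO | intermediate
4 | (Z)-tert-butyl[(3-iodo-2-methylprop-2-en-1-yl)oxy]dimethylsilane | I/C=C(/C)CO[Si](C)(C)C(C)(C)C | intermediate
5 | (Z)-[3-(tert-butyldimethylsilyloxy)-2-methylprop-1-en-1-yl]lithium (not isolated) | [Li]/C=C(/C)CO[Si](C)(C)C(C)(C)C | intermediate
6 | (Z)-4-(tert-butyldimethylsilyloxy)-3-methylbut-2-enal | O=C/C=C(/C)CO[Si](C)(C)C(C)(C)C | intermediate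
7 | methyl prop-2-ynoate | C#CC(=O)OC | starting material
8 | methyl 3-(methylzincio)prop-2-ynoate (not isolated) | C[Zn]C#CC(=O)OC | intermediate
9 | methyl (4R,5Z)-7-(tert-butyldimethylsilyloxy)-4-hydroxy-6-methylhept-5-en-2-ynoate | COC(=O)C#C[C@H](O)/C=C(/C)CO[Si](C)(C)C(C)(C)C | intermediate
10 | sodium cyclic alkoxy(alkenyl)bis(2-methoxyethoxy)aluminate of 9, Al on C2 and O on C4 (not isolated) | [Na+].COCCO[Al-]1(OCCOC)O[C@H](/C=C(/C)CO[Si](C)(C)C(C)(C)C)C=C1C(=O)OC | intermediate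
11 | methyl (2Z,4R,5Z)-7-(tert-butyldimethylsilyloxy)-4-hydroxy-2-iodo-6-methylhepta-2,5-dienoate | COC(=O)/C(I)=C/[C@H](O)/C=C(/C)CO[Si](C)(C)C(C)(C)C | intermediate
12 | methyl (2Z,4R,5Z)-4,7-bis(tert-butyldimethylsilyloxy)-2-iodo-6-methylhepta-2,5-dienoate | COC(=O)/C(I)=C/[C@H](O[Si](C)(C)C(C)(C)C)/C=C(/C)CO[Si](C)(C)C(C)(C)C | intermediate
13 | methyl (2E,4R,5Z)-4,7-bis(tert-butyldimethylsilyloxy)-2-(hydroxymethyl)-6-methylhepta-2,5-dienoate | COC(=O)/C(CO)=C/[C@H](O[Si](C)(C)C(C)(C)C)/C=C(/C)CO[Si](C)(C)C(C)(C)C | intermediate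
14 | methyl (2Z,4R,5Z)-2-(bromomethyl)-4,7-bis(tert-butyldimethylsilyloxy)-6-methylhepta-2,5-dienoate | COC(=O)/C(CBr)=C/[C@H](O[Si](C)(C)C(C)(C)C)/C=C(/C)CO[Si](C)(C)C(C)(C)C | intermediate
15 | 2-methylprop-2-en-1-ol | C=C(C)CO | starting material
16 | (S)-(2-methyloxiran-2-yl)methanol | OC[C@@]1(C)CO1 | intermediate
17 | (R)-2-methylpent-4-ene-1,2-diol | OC[C@](C)(O)CC=C | intermediate
18 | (R)-2-methyl-1,2-bis(triethylsilyloxy)pent-4-ene | CC[Si](CC)(CC)OC[C@](C)(O[Si](CC)(CC)CC)CC=C | intermediate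
19 | (R)-2-methyl-2-(triethylsilyloxy)pent-4-en-1-ol | OC[C@](C)(O[Si](CC)(CC)CC)CC=C | intermediate
20 | (R)-2-methyl-2-(triethylsilyloxy)pent-4-enal | O=C[C@](C)(O[Si](CC)(CC)CC)CC=C | intermediate
21 | triethyl{[(3R,1E)-1-iodo-3-methylhexa-1,5-dien-3-yl]oxy}silane | I/C=C/[C@](C)(O[Si](CC)(CC)CC)CC=C | intermediate
22 | (4R,5E)-6-iodo-4-methyl-4-(triethylsilyloxy)hex-5-ene-1,2-diol, both C2 epimers (not isolated) | I/C=C/[C@](C)(O[Si](CC)(CC)CC)CC(O)CO | intermediate
23 | (3R,4E)-5-iodo-3-methyl-3-(triethylsilyloxy)pent-4-enal | I/C=C/[C@](C)(O[Si](CC)(CC)CC)CC=O | intermediate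
24 | allylindium bromide from 14, drawn as the dibromide (not isolated) | COC(=O)/C(C[In](Br)Br)=C/[C@H](O[Si](C)(C)C(C)(C)C)/C=C(/C)CO[Si](C)(C)C(C)(C)C | intermediate
25 | methyl (3R,4R,6R,7E)-3-[(1R,2Z)-1,4-bis(tert-butyldimethylsilyloxy)-3-methylbut-2-en-1-yl]-4-hydroxy-8-iodo-6-methyl-2-methylidene-6-(triethylsilyloxy)oct-7-enoate | C=C(C(=O)OC)[C@@H]([C@H](O[Si](C)(C)C(C)(C)C)/C=C(/C)CO[Si](C)(C)C(C)(C)C)[C@H](O)C[C@@](C)(O[Si](CC)(CC)CC)/C=C/I | intermediate
26 | (Z)-2-methylbut-2-enoic acid (angelic acid) | C/C=C(/C)C(=O)O | starting material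
27 | (Z)-2-methylbut-2-enoic 2,4,6-trichlorobenzoic anhydride (not isolated) | C/C=C(/C)C(=O)OC(=O)c1c(Cl)cc(Cl)cc1Cl | intermediate
28 | methyl (3R,4R,6R,7E)-3-[(1R,2Z)-1,4-bis(tert-butyldimethylsilyloxy)-3-methylbut-2-en-1-yl]-8-iodo-6-methyl-4-{[(2Z)-2-methylbut-2-enoyl]oxy}-2-methylidene-6-(triethylsilyloxy)oct-7-enoate | C=C(C(=O)OC)[C@@H]([C@H](O[Si](C)(C)C(C)(C)C)/C=C(/C)CO[Si](C)(C)C(C)(C)C)[C@H](OC(=O)/C(C)=C\C)C[C@@](C)(O[Si](CC)(CC)CC)/C=C/I | intermediate
29 | methyl (3S,4R,6R,7E)-3-[(1R,2Z)-1,4-dihydroxy-3-methylbut-2-en-1-yl]-6-hydroxy-8-iodo-6-methyl-4-{[(2Z)-2-methylbut-2-enoyl]oxy}-2-methylideneoct-7-enoate (not isolated) | C=C(C(=O)OC)[C@@H]([C@H](O)/C=C(/C)CO)[C@H](OC(=O)/C(C)=C\C)C[C@@](C)(O)/C=C/I | intermediate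
30 | (1R,3R,4E)-3-hydroxy-1-{(2R,3R)-2-[(1Z)-3-hydroxy-2-methylprop-1-en-1-yl]-4-methylidene-5-oxooxolan-3-yl}-5-iodo-3-methylpent-4-en-1-yl (2Z)-2-methylbut-2-enoate | C=C1C(=O)O[C@H](/C=C(/C)CO)[C@H]1[C@H](OC(=O)/C(C)=C\C)C[C@@](C)(O)/C=C/I | intermediate
31 | (1R,3R,4E)-3-hydroxy-5-iodo-3-methyl-1-{(2R,3R)-2-[(1Z)-2-methyl-3-oxoprop-1-en-1-yl]-4-methylidene-5-oxooxolan-3-yl}pent-4-en-1-yl (2Z)-2-methylbut-2-enoate | C=C1C(=O)O[C@H](/C=C(/C)C=O)[C@H]1[C@H](OC(=O)/C(C)=C\C)C[C@@](C)(O)/C=C/I | intermediate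
32 | E-alkenylchromium dichloride from 31 (not isolated) | C=C1C(=O)O[C@H](/C=C(/C)C=O)[C@H]1[C@H](OC(=O)/C(C)=C\C)C[C@@](C)(O)/C=C/[Cr](Cl)Cl | intermediate
33 | (3aR,4R,6R,7E,9R,10Z,11aR)-6,9-dihydroxy-6,10-dimethyl-3-methylidene-2-oxo-2,3,3a,4,5,6,9,11a-octahydrocyclodeca[b]furan-4-yl (2Z)-2-methylbut-2-enoate | C=C1C(=O)O[C@@H]2/C=C(/C)[C@H](O)/C=C/[C@](C)(O)C[C@@H](OC(=O)/C(C)=C\C)[C@@H]12 | target

**Step count**
Total: 20 steps. Longest linear sequence: 13 steps (steps 1–8 and 16–20); fragment B (steps 9–15) is made in parallel.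

**Steps most likely to fail, with fallbacks**

Step 16 (fragment coupling). The risk is twofold: the facial selectivity at C7 rests on an allylic-strain model that has not been tested on this substrate, and the indium salts in water may lactonise the new C8–OH onto the ester. The fallback sets out from 14 and comes back at 25. Bromide 14 is borylated (B2pin2, Pd2(dba)3, KOAc, DMSO, rt) to methyl (2E,4R,5Z)-4,7-bis(tert-butyldimethylsilyloxy)-6-methyl-2-[(4,4,5,5-tetramethyl-1,3,2-dioxaborolan-2-yl)methyl]hepta-2,5-dienoate F1. This isolable allylboronate is then combined with aldehyde 23 under anhydrous conditions (toluene, 70 °C, or Sc(OTf)3 catalysis at low temperature). The tight boron-centred chair enforces the 7,8-syn outcome, and oxidative work-up of the borate returns 25 without aqueous Lewis acid.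

Step 17 (angeloylation). The C8 hydroxyl is hindered and sits γ to the ester, so slow acylation at 75 °C may lose out to lactonisation, and angelates isomerise easily to tiglates. The fallback sets out from 25 and comes back at 28. Alcohol 25 is acylated at room temperature with 2-[bis(2,2,2-trifluoroethoxy)phosphoryl]propanoic acid (DCC, DMAP, CH2Cl2) to the C8 phosphonopropanoate of 25 F2. A Still–Gennari olefination with acetaldehyde (KN(SiMe3)2, 18-crown-6, THF, −78 °C) then builds the Z-trisubstituted double bond in place and gives 28.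

Step 20 (macrocyclisation). The ten-membered ring is strained, and the configuration at C3 depends on a ring-forming conformation that is not known in advance. The fallback sets out from 31 and comes back at 33. The Nozaki–Hiyama–Kishi closure is run as in step 20; if the 9S (C3) epimer of 33 F3 predominates, the crude allylic alcohol is oxidised (MnO2, CH2Cl2) to (3aR,4R,6R,7E,10Z,11aR)-6-hydroxy-6,10-dimethyl-3-methylidene-2,9-dioxo-2,3,3a,4,5,6,9,11a-octahydrocyclodeca[b]furan-4-yl (2Z)-2-methylbut-2-enoate F4. This cross-conjugated dienone is reduced 1,2 under reagent control (CBS oxazaborolidine with catecholborane, −78 °C, enantiomer chosen empirically for 3R; or NaBH4/CeCl3·7H2O) to give 33.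

**Further compounds**
F1 | step 16 | methyl (2E,4R,5Z)-4,7-bis(tert-butyldimethylsilyloxy)-6-methyl-2-[(4,4,5,5-tetramethyl-1,3,2-dioxaborolan-2-yl)methyl]hepta-2,5-dienoate | COC(=O)/C(CB1OC(C)(C)C(C)(C)O1)=C/[C@H](O[Si](C)(C)C(C)(C)C)/C=C(/C)CO[Si](C)(C)C(C)(C)C
F2 | step 17 | C8 phosphonopropanoate of 25: methyl (3R,4R,6R,7E)-3-[(1R,2Z)-1,4-bis(tert-butyldimethylsilyloxy)-3-methylbut-2-en-1-yl]-4-({2-[bis(2,2,2-trifluoroethoxy)phosphoryl]propanoyl}oxy)-8-iodo-6-methyl-2-methylidene-6-(triethylsilyloxy)oct-7-enoate | C=C(C(=O)OC)[C@@H]([C@H](O[Si](C)(C)C(C)(C)C)/C=C(/C)CO[Si](C)(C)C(C)(C)C)[C@H](OC(=O)C(C)P(=O)(OCC(F)(F)F)OCC(F)(F)F)C[C@@](C)(O[Si](CC)(CC)CC)/C=C/I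
F3 | step 20 | 9S (C3) epimer of 33: (3aR,4R,6R,7E,9S,10Z,11aR)-6,9-dihydroxy-6,10-dimethyl-3-methylidene-2-oxo-2,3,3a,4,5,6,9,11a-octahydrocyclodeca[b]furan-4-yl (2Z)-2-methylbut-2-enoate | C=C1C(=O)O[C@@H]2/C=C(/C)[C@@H](O)/C=C/[C@](C)(O)C[C@@H](OC(=O)/C(C)=C\C)[C@@H]12
F4 | step 20 | (3aR,4R,6R,7E,10Z,11aR)-6-hydroxy-6,10-dimethyl-3-methylidene-2,9-dioxo-2,3,3a,4,5,6,9,11a-octahydrocyclodeca[b]furan-4-yl (2Z)-2-methylbut-2-enoate | C=C1C(=O)O[C@@H]2/C=C(/C)C(=O)/C=C/[C@](C)(O)C[C@@H](OC(=O)/C(C)=C\C)[C@@H]12
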